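**Retrosynthetic overview**
- The ring is not acylated. The cyclohexane-1,3-dione is closed in the last step by a Dieckmann (intramolecular Claisen) C-acylation that isomerises an acyclic γ-lactone β-diketone into the target. The lactone serves as both hydroxyl protection and latent ester, so no protecting groups are used.
- The lactone β-diketone comes from crossed Claisen acylation of the kinetic enolate of (8E,10E)-nonadeca-8,10-dien-2-one with (R)-5-oxotetrahydrofuran-2-carbonyl chloride. The stereocentre is bought in and its C–O and C–H bonds are never broken.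
- The methyl ketone comes from an acetoacetic ester synthesis on (5E,7E)-1-chlorohexadeca-5,7-diene.
- The E,E-diene comes from Suzuki–Miyaura coupling of (E)-6-chloro-1-iodohex-1-ene with the E-alkenylboronate of dec-1-yne.
- Ring order: only one carbocycle. Ring bond C2–C1 is made in the acylation step and ring bond C2–C3 in the final step, where the six-membered ring closes as the lactone opens.

Assumption: 1,3-dicarbonyl compounds are written as single tautomers (they equilibrate freely), and cyclopentadienyl ligands are drawn as σ-bonded rings in SMILES strings.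

**Route**

Step 1
Reactants: 1 6-chlorohex-1-yne
Product: 3 (E)-6-chloro-1-iodohex-1-ene, via alkenylzirconocene chloride 2 (not isolated)
Conditions: Cp2Zr(H)Cl (1.2 equiv.), THF, rt, 1 h; then I2 (1.2 equiv.), 0 °C
Reagents that add atoms: iodine, I-I
Why: Schwartz hydrozirconation adds Zr–H syn with zirconium at the terminal carbon, and iodinolysis of the C–Zr bond goes with retention, so the E-alkenyl iodide forms while the primary chloride is untouched.

Step 2
Reactants: 4 dec-1-yne; 3 (E)-6-chloro-1-iodohex-1-ene
Product: 6 (5E,7E)-1-chlorohexadeca-5,7-diene, via decenyl benzodioxaborole 5 (not isolated)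
Conditions: catecholborane (1.05 equiv.), neat, 70 °C, 2 h; then 3, Pd(PPh3)4 (3 mol%), 2 M aq. NaOH, THF, 65 °C
Reagents that add atoms: none
Why: syn-hydroboration gives the E-alkenylboronate, and Suzuki–Miyaura coupling (zerovalent palladium inserts only into the C–I bond, not the alkyl C–Cl bond) joins the two alkenyl units with retention at both, which sets the E,E-diene.

Step 3
Reactants: 6 (5E,7E)-1-chlorohexadeca-5,7-diene; 7 ethyl acetoacetate (1.3 equiv.)
Product: 11 (8E,10E)-nonadeca-8,10-dien-2-one, via dienyl iodide 8 (not isolated), via alkylated keto ester 9 (not isolated), via keto acid 10 (not isolated)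
Conditions: NaOEt (1.2 equiv.), NaI (0.1 equiv.), EtOH, reflux; then 2 M aq. NaOH, rt → 50 °C; then 2 M HCl to pH 2, 60 °C (−CO2)
Reagents that add atoms: none
Why: acetoacetic ester synthesis (iodide-assisted SN2 C-alkylation of the acetoacetate enolate, saponification, decarboxylation of the β-keto acid) gives the methyl ketone with five methylenes between carbonyl and diene, and the isolated diene is inert to these conditions.

Step 4
Reactants: 12 (R)-5-oxotetrahydrofuran-2-carboxylic acid
Product: 13 (R)-5-oxotetrahydrofuran-2-carbonyl chloride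
Conditions: (COCl)2 (1.3 equiv.), DMF (cat.), CH2Cl2, 0 °C → rt; concentrate, use crude
Reagents that add atoms: oxalyl chloride, ClC(=O)C(Cl)=O
Why: DMF-catalysed (Vilsmeier-type) chlorination makes the acyl chloride without base, so the α-acyloxy stereocentre cannot epimerise through a ketene and the γ-lactone stays intact.

Step 5
Reactants: 11 (8E,10E)-nonadeca-8,10-dien-2-one (2.0 equiv.); 13 (R)-5-oxotetrahydrofuran-2-carbonyl chloride (1.0 equiv.)
Product: 15 (5R)-5-[(9E,11E)-3-oxoicosa-9,11-dienoyl]oxolan-2-one, via lithium enolate 14 (not isolated)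
Conditions: LiN(SiMe3)2 (2.0 equiv.), toluene–THF, −78 °C, 45 min; then 13, −78 °C, 30 min; 1 M HCl quench; excess 11 recovered
Reagents that add atoms: none
Why: crossed Claisen-type C-acylation in which the hindered amide removes the methyl proton under kinetic control, the acyl chloride (far more electrophilic than the lactone carbonyl) acylates the enolate carbon at −78 °C, and the second enolate equivalent rather than free amide base deprotonates the β-diketone product, so the stereocentre of 13 is carried into 15 unchanged.

Step 6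
Reactants: 15 (5R)-5-[(9E,11E)-3-oxoicosa-9,11-dienoyl]oxolan-2-one
Product: 17 (6R)-3,6-dihydroxy-2-[(7E,9E)-octadeca-7,9-dienoyl]cyclohex-2-en-1-one, via hydroxy methyl ester 16 (not isolated)
Conditions: NaOMe (3.0 equiv.), degassed MeOH, Ar, 0 °C → reflux; then cold 1 M HCl to pH 3
Reagents that add atoms: none
Why: Proposed new method: methoxide first deprotonates the β-diketone (which blocks retro-Claisen cleavage and, through the negative charge, enolisation toward the adjacent stereocentre), then opens the activated α-keto γ-lactone to hydroxy methyl ester 16, whose diketonate carbon attacks the ester in a 6-exo-trig Dieckmann condensation driven by formation of the strongly stabilised triketonate, so the lactone acyl group moves from O to C in a net isomerisation and the (R) C–O stereocentre is never broken; the closest known reactions are the Lacey–Dieckmann cyclisation of N-acetoacetyl amino esters to 3-acyltetramic acids and the base-mediated Claisen cyclisation of 5,7-dioxo esters to 2-acylcyclohexane-1,3-diones.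

**Compound list**
1 | 6-chlorohex-1-yne | ClCCCCC#C | starting material
2 | chlorobis(cyclopentadienyl)[(E)-6-chlorohex-1-en-1-yl]zirconium | ClCCCC/C=C/[Zr](Cl)(C1C=CC=C1)C1C=CC=C1 | intermediate
3 | (E)-6-chloro-1-iodohex-1-ene | ClCCCC/C=C/I | intermediate
4 | dec-1-yne | CCCCCCCCC#C | starting material
5 | (E)-2-(dec-1-en-1-yl)-1,3,2-benzodioxaborole | CCCCCCCC/C=C/B1Oc2ccccc2O1 | intermediate
6 | (5E,7E)-1-chlorohexadeca-5,7-diene | CCCCCCCC/C=C/C=C/CCCCCl | intermediate
7 | ethyl acetoacetate | CCOC(=O)CC(C)=O | starting material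
8 | (5E,7E)-1-iodohexadeca-5,7-diene | CCCCCCCC/C=C/C=C/CCCCI | intermediate
9 | ethyl (7E,9E)-2-acetyloctadeca-7,9-dienoate (racemic at C2) | CCCCCCCC/C=C/C=C/CCCCC(C(C)=O)C(=O)OCC | intermediate
10 | (7E,9E)-2-acetyloctadeca-7,9-dienoic acid (racemic at C2) | CCCCCCCC/C=C/C=C/CCCCC(C(C)=O)C(O)=O | intermediate
11 | (8E,10E)-nonadeca-8,10-dien-2-one | CCCCCCCC/C=C/C=C/CCCCCC(C)=O | intermediate
12 | (R)-5-oxotetrahydrofuran-2-carboxylic acid | OC(=O)[C@H]1CCC(=O)O1 | starting material
13 | (R)-5-oxotetrahydrofuran-2-carbonyl chloride | ClC(=O)[C@H]1CCC(=O)O1 | intermediate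
14 | lithium (8E,10E)-nonadeca-1,8,10-trien-2-olate | [Li+].[O-]C(=C)CCCCC/C=C/C=C/CCCCCCCC | intermediate
15 | (5R)-5-[(9E,11E)-3-oxoicosa-9,11-dienoyl]oxolan-2-one | CCCCCCCC/C=C/C=C/CCCCCC(=O)CC(=O)[C@H]1CCC(=O)O1 | intermediate
16 | methyl (4R,13E,15E)-4-hydroxy-5,7-dioxotetracosa-13,15-dienoate | CCCCCCCC/C=C/C=C/CCCCCC(=O)CC(=O)[C@H](O)CCC(=O)OC | intermediate
17 | (6R)-3,6-dihydroxy-2-[(7E,9E)-octadeca-7,9-dienoyl]cyclohex-2-en-1-one (CNP0169831.1) | CCCCCCCC/C=C/C=C/CCCCCC(=O)C1=C(O)CC[C@@H](O)C1=O | target

**Totals**
Total step count: 6. Longest linear sequence: 5 steps (1 → 2 → 3 → 5 → 6); step 4 is a one-step side branch.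

**Three steps most likely to fail**

Step 6 (lactone opening and Dieckmann closure with a free hydroxyl). The hydroxy ester may relactonise faster than it cyclises, may form a 3(2H)-furanone on acidification, or may lose optical purity. The fallback closes the ring on a silyl-protected diester; it sets out from 12 and 11 and comes back to the route at 17. Compound 12 is opened and esterified (MeOH, cat. H2SO4, reflux) to dimethyl (R)-2-hydroxypentanedioate F1, which is silylated (TBSCl, imidazole, DMF) to dimethyl (R)-2-[(tert-butyldimethylsilyl)oxy]pentanedioate F2. Enolate 14, made from 11 with LiN(SiMe3)2 (2.2 equiv. of base, THF, −78 → 0 °C), is acylated by F2. This gives methyl (4R,13E,15E)-4-[(tert-butyldimethylsilyl)oxy]-5,7-dioxotetracosa-13,15-dienoate F3 together with its regioisomer methyl (2R,13E,15E)-2-[(tert-butyldimethylsilyl)oxy]-5,7-dioxotetracosa-13,15-dienoate F4. Because the tricarbonyl unit of the ring is symmetric, both close with KOC(CH3)3 in THF at 0 °C to the same silyl ether, (6R)-6-[(tert-butyldimethylsilyl)oxy]-3-hydroxy-2-[(7E,9E)-octadeca-7,9-dienoyl]cyclohex-2-en-1-one F5. HF·pyridine in THF at 0 °C then gives 17.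

Step 5 (enolate acylation). Risks are O-acylation, incomplete methyl-versus-methylene selectivity, partial epimerisation of the α-acyloxy acyl donor, and the need for two equivalents of 11. The fallback replaces the Claisen acylation by an aldol addition with 1:1 stoichiometry followed by oxidation; it sets out from 13 and 11 and comes back at 15. Compound 13 is reduced to (R)-5-oxotetrahydrofuran-2-carbaldehyde F6 (Bu3SnH, Pd(PPh3)4 cat., THF, rt). Compound 11 is converted with LiN(iPr)2 (1.05 equiv., THF, −78 °C) into 14, which adds to F6 to give (5R)-5-[(9E,11E)-1-hydroxy-3-oxoicosa-9,11-dien-1-yl]oxolan-2-one F7 as a mixture of carbinol epimers, which does not matter. Dess–Martin periodinane (CH2Cl2, NaHCO3, rt) oxidises F7 to 15.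

Step 2 (one-pot hydroboration and Suzuki coupling). Risks are regioisomeric or double hydroboration, homocoupling, and loss of E,E purity that cannot be corrected later. The fallback drops boron, base and water for a zirconium-based alkenyl–alkenyl coupling; it sets out from 4 and 3 and comes back at 6. Compound 4 is hydrozirconated with Cp2Zr(H)Cl (THF, rt) to chlorobis(cyclopentadienyl)[(E)-dec-1-en-1-yl]zirconium F8, which couples with 3 under Pd(PPh3)4 catalysis (THF, rt) in a Negishi-type reaction with retention at both alkenyl carbons to give 6.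

**Further compounds**
F1 | step 6 | dimethyl (R)-2-hydroxypentanedioate | COC(=O)[C@H](O)CCC(=O)OC
F2 | step 6 | dimethyl (R)-2-[(tert-butyldimethylsilyl)oxy]pentanedioate | COC(=O)[C@H](O[Si](C)(C)C(C)(C)C)CCC(=O)OC
F3 | step 6 | methyl (4R,13E,15E)-4-[(tert-butyldimethylsilyl)oxy]-5,7-dioxotetracosa-13,15-dienoate | CCCCCCCC/C=C/C=C/CCCCCC(=O)CC(=O)[C@H](O[Si](C)(C)C(C)(C)C)CCC(=O)OC
F4 | step 6 | methyl (2R,13E,15E)-2-[(tert-butyldimethylsilyl)oxy]-5,7-dioxotetracosa-13,15-dienoate | CCCCCCCC/C=C/C=C/CCCCCC(=O)CC(=O)CC[C@@H](O[Si](C)(C)C(C)(C)C)C(=O)OC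
F5 | step 6 | (6R)-6-[(tert-butyldimethylsilyl)oxy]-3-hydroxy-2-[(7E,9E)-octadeca-7,9-dienoyl]cyclohex-2-en-1-one | CCCCCCCC/C=C/C=C/CCCCCC(=O)C1=C(O)CC[C@@H](O[Si](C)(C)C(C)(C)C)C1=O
F6 | step 5 | (R)-5-oxotetrahydrofuran-2-carbaldehyde | O=C[C@H]1CCC(=O)O1
F7 | step 5 | (5R)-5-[(9E,11E)-1-hydroxy-3-oxoicosa-9,11-dien-1-yl]oxolan-2-one | CCCCCCCC/C=C/C=C/CCCCCC(=O)CC(O)[C@H]1CCC(=O)O1
F8 | step 2 | chlorobis(cyclopentadienyl)[(E)-dec-1-en-1-yl]zirconium | CCCCCCCC/C=C/[Zr](Cl)(C1C=CC=C1)C1C=CC=C1
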